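**Retrosynthetic overview**

1. Target ⇐ C8 ketone: the 8,17-epoxide is added last by Corey–Chaykovsky methylene transfer, and the spiro-lactone carbonyl C16 is carried as a methyl acetal until a Jones oxidation.
2. Enabling feature: in ring B (C5–C6–C7–C8–C9–C10) the ketone-level carbon C8 (the spiro-epoxide carbon) is the direct neighbour of C9, which carries the tetrahydrofuran oxygen and is bonded to quaternary C10. This α-alkoxy ketone is the product pattern of a 1,2-shift onto an oxocarbenium ion, so ring B is made from the five-membered ring C5–C6–C7–C8–C10 by moving C10 from C8 to C9 while the tetrahydrofuran ring closes on an alkyne.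
3. Cascade substrate (tertiary propargylic alcohol at C8, tertiary homopropargylic alcohol at C13) ⇐ alkynylcerium addition of a C9/C11–C16 fragment to a bicyclic keto lactone; C13 comes from (R)-malic acid by alkylation with self-regeneration of the stereocentre.
4. Keto lactone ⇐ (S)-bicyclic enedione (C10 bought): C4 by carboxylation and deconjugative methylation, C3 deoxygenation, 19,6β-lactone and 5α-H by iodolactonisation and radical deiodination.
5. Ring order: ring A and the five-membered ring (bought) → 19,6-lactone → masked butyrolactone ring (fragment) → tetrahydrofuran ring and six-membered ring B together → butyrolactone carbonyl → epoxide.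

Key step: step 14

Remark: atoms of all intermediates carry the labdane numbers of the target atoms they become (ring A = C1–C5 + C10; C18 = CH3 on C4; C19 = carboxyl carbon on C4; C20 = CH3 on C10; C17 = epoxide CH2; C16 = spiro-lactone carbonyl), α/β mean below/above the plane with C20 β, and the methyl acetal fragment and its descendants are carried as mixtures of epimers at the acetal carbon C16 until that carbon becomes a carbonyl.

**Fragment A (keto lactone)**

Step 1
Reactants: 1 (7aS)-7a-methyl-2,3,7,7a-tetrahydro-1H-indene-1,5(6H)-dione
Product: 2 enone ketal (C8 ketone as 1,3-dioxolane)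
Conditions: ethylene glycol, p-TsOH·H2O (cat.), 4 Å MS, CH2Cl2, rt
Reagents that add atoms: ethylene glycol, OCCO
Why: Chemoselective ketalisation, because the saturated cyclopentanone reacts much faster than the conjugated enone carbonyl; no stereocentre is touched.

Step 2
Reactants: 2 enone ketal
Product: 3 enone acid (CO2H on C4)
Conditions: MeOMgOCO2Me (2 M in DMF), 125 °C; then 1 M HCl, 0 °C
Reagents that add atoms: magnesium methyl carbonate, CO[Mg]OC(=O)OC
Why: Carboxylation of the thermodynamic dienolate at the α-carbon C4 with magnesium methyl carbonate, driven by the magnesium chelate of the vinylogous β-keto acid; the enone is the only enolisable carbonyl.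

Step 3
Reactants: 3 enone acid
Product: 4 keto ester (C3=O; C4 with CH3 α and CO2CH3 β; C5=C6)
Conditions: K2CO3, MeI (excess), acetone, 40 °C
Reagents that add atoms: iodomethane, CI
Why: O-alkylation of the carboxylate followed by deconjugative C-alkylation of the vinylogous β-keto ester dienolate at C4; MeI should enter anti to the angular C20 methyl, which leaves the ester β (cis to C20) and sets C4.

Step 4
Reactants: 4 keto ester
Product: 6 deoxo ester (C3 = CH2), via tosylhydrazone 5 (not isolated)
Conditions: TsNHNH2, EtOH, 75 °C; evaporate; catecholborane, CHCl3, 0 °C → rt; then NaOAc·3H2O, reflux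
Reagents that add atoms: none
Why: Reductive deoxygenation of a ketone through its tosylhydrazone (hydride addition to C=N, loss of sulfinate, diazene fragmentation); the isolated C5=C6 alkene, the ester and the ketal are inert, and C4 is not enolisable.

Step 5
Reactants: 6 deoxo ester
Product: 7 β,γ-unsaturated acid
Conditions: n-PrSLi, HMPA, rt; then 1 M HCl, 0 °C
Reagents that add atoms: none
Why: SN2 O-demethylation by thiolate, the usual answer to a neopentyl axial ester that resists saponification; no stereocentre is touched.

Step 6
Reactants: 7 β,γ-unsaturated acid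
Product: 8 iodo lactone (19,6β-olide, 5α-iodide)
Conditions: I2, KI, NaHCO3, CH2Cl2/H2O, rt, dark
Reagents that add atoms: iodine, II
Why: Iodolactonisation with 5-endo closure on C6 (attack at C5, flanked by two quaternary carbons, would give a strained β-lactone); the β-carboxylate can reach C6 only from the β-face, so O–C6 is set β and iodine adds to C5 from the α-face.

Step 7
Reactants: 8 iodo lactone
Product: 9 lactone ketal
Conditions: n-Bu3SnH, AIBN (cat.), PhH, 80 °C
Reagents that add atoms: none
Why: Radical deiodination; the planar C5 radical can take hydrogen only from the α-face, because the β-face carries the lactone bridge and C20, which sets 5α-H and the trans ring fusion.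

Step 8
Reactants: 9 lactone ketal
Product: 10 keto lactone (C8 ketone)
Conditions: 1 M HCl, THF, rt
Reagents that add atoms: water, O
Why: Acid-catalysed ketal hydrolysis; the γ-lactone survives and no stereocentre is α to the released ketone except quaternary C10.

**Fragment B (C9/C11–C16)**

Step 9
Reactants: 11 (R)-malic acid
Product: 12 cis-dioxolanone acid, 2-[(2R,4R)-2-tert-butyl-5-oxo-1,3-dioxolan-4-yl]acetic acid
Conditions: t-BuCHO, p-TsOH (cat.), H2SO4 (cat.), pentane, reflux with azeotropic removal of water; recrystallise
Reagents that add atoms: pivalaldehyde, CC(C)(C)C=O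
Why: Acetalisation of the α-hydroxy acid unit to the 1,3-dioxolan-4-one; the cis isomer is thermodynamically favoured and crystalline, and its acetal carbon stores the chirality (self-regeneration of stereocentres).

Step 10
Reactants: 12 cis-dioxolanone acid
Product: 13 propargylated dioxolanone acid (2R,4R)
Conditions: LiN(SiMe3)2 (2.1 equiv), THF, −78 °C; propargyl bromide, −78 → −20 °C; then 1 M HCl
Reagents that add atoms: propargyl bromide, C#CCBr
Why: Alkylation of the carboxylate/enolate dianion; the electrophile enters trans to the tert-butyl group, so the quaternary C13 is formed with overall retention.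

Step 11
Reactants: 13 propargylated dioxolanone acid
Product: 15 (3R)-3-hydroxy-3-(prop-2-yn-1-yl)oxolan-2-one, via hydroxy dioxolanone 14 (not isolated)
Conditions: i-BuOCOCl, N-methylmorpholine, THF, −15 °C; NaBH4, THF/H2O, −15 → 0 °C; then p-TsOH (cat.), CH2Cl2, rt
Reagents that add atoms: none
Why: Mixed-anhydride activation and borohydride reduction is selective for the free acid over the alkyne, and acid then drives translactonisation of the new primary alcohol onto the dioxolanone carbonyl with loss of pivalaldehyde; C13 is untouched.

Step 12
Reactants: 15 (3R)-3-hydroxy-3-(prop-2-yn-1-yl)oxolan-2-one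
Product: 17 (3R)-2-methoxy-3-(prop-2-yn-1-yl)oxolan-3-ol (both C2 epimers), via lactol 16 (not isolated)
Conditions: i-Bu2AlH (2.2 equiv), CH2Cl2, −78 °C; aqueous potassium sodium tartrate; then MeOH, PPTS (cat.), rt
Reagents that add atoms: methanol, CO
Why: Lactone-to-lactol reduction at −78 °C and acid-catalysed acetalisation mask C16 at the aldehyde level so that it survives the organometallic step; the acetal centre is left as a mixture because it later becomes C=O.

**Union and endgame**

Step 13
Reactants: 17 (3R)-2-methoxy-3-(prop-2-yn-1-yl)oxolan-3-ol; 10 keto lactone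
Product: 18 alkyne diol (8β-OH, 8α-alkynyl, 13R)
Conditions: 17 (1.3 equiv), n-BuLi (2.6 equiv), THF, −78 → −20 °C; CeCl3 (anhydrous), −78 °C; then 10, −78 °C; aqueous NH4Cl
Reagents that add atoms: none
Why: 1,2-Addition of an alkynylcerium reagent to a hindered enolisable ketone; attack anti to the angular methyl and the β-lactone bridge should give the 8β-carbinol, while the low basicity at −78 °C avoids enolisation with β-elimination of the C6 acyloxy group and the hindered lactone is not attacked.

Step 14
Reactants: 18 alkyne diol
Product: 20 spiro ketone (C8=O, 9α-O, C16 methyl acetal), via enol ether carbinol 19 (not isolated)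
Conditions: Ph3PAuNTf2 (5 mol %), 4 Å MS, CH2Cl2, 0 °C → rt; then (+)-camphor-10-sulfonic acid (10 mol %), 0 °C → rt
Reagents that add atoms: none
Why: Proposed new method: a one-flask cycloisomerisation/semipinacol cascade on an unstrained cyclopentanol has not been shown as such; mechanistically, monovalent gold activates the C9≡C11 alkyne, the C13 hydroxyl closes the tetrahydrofuran ring 5-endo-dig at C9 to give enol ether 19, and protonation at C11 gives a cyclic oxocarbenium ion at C9 that is quenched by a 1,2-shift of C10 from C8 to C9 with release of the C8 carbonyl, so that ring B grows from five to six atoms by ring expansion and not by a second ring closure. The closest known reaction types are the gold-catalysed 5-endo-dig cyclisation of homopropargylic alcohols to 2,3-dihydrofurans and the acid-induced pinacol-type ring expansion of 1-(4,5-dihydrofuran-2-yl)cycloalkanols to oxaspirocyclic ketones. C9 is the only new stereocentre: C10 migrates with retention across the α-face onto the oxocarbenium carbon in the rotamer that keeps O9 anti to the 8β-hydroxyl (opposed C–O dipoles, leading directly to the chair α-alkoxy ketone with axial oxygen), which should place O9 α and C11 β, while C13 is carried in from 17. The step needs migration of C10 and not C7, secured by the better migrating ability of the fully substituted carbon and by the fact that C7 migration would put the ketone between two quaternary carbons; it also needs cyclisation to outrun Meyer–Schuster isomerisation of the propargylic alcohol, secured by the tethered hydroxyl and by adding the acid only after the alkyne is consumed.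

Step 15
Reactants: 20 spiro ketone
Product: 21 keto dilactone
Conditions: CrO3, H2SO4, H2O, acetone, 0 °C → rt
Reagents that add atoms: water, O
Why: Jones oxidation of a cyclic methyl acetal (hydrolysis in the flask to the lactol, then chromic acid oxidation to the γ-lactone); C9 and C13 are quaternary and no stereocentre is touched.

Step 16
Reactants: 21 keto dilactone
Product: 22 target (CNP0105047.2)
Conditions: Me3S+ I−, KN(SiMe3)2, THF, −10 → 0 °C
Reagents that add atoms: trimethylsulfonium iodide, C[S+](C)C.[I-]
Why: Corey–Chaykovsky epoxidation; the ylide should add to C8 from the α-face (equatorial attack, the β-face being blocked by the 1,3-diaxial C20 methyl and O6), so C17 ends α-equatorial and the epoxide oxygen β-axial as in the target.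

**Compound list**

1 | (7aS)-7a-methyl-2,3,7,7a-tetrahydro-1H-indene-1,5(6H)-dione | C[C@]12CCC(=O)C=C1CCC2=O | starting material
2 | enone ketal: (7a'S)-7a'-methyl-2',3',7',7a'-tetrahydrospiro[1,3-dioxolane-2,1'-inden]-5'(6'H)-one | C[C@]12CCC(=O)C=C1CCC23OCCO3 | intermediate
3 | enone acid: 4-carboxylic acid of 2 (C3=O, C4=C5, C8 dioxolane) | C[C@]12CCC(=O)C(C(=O)O)=C1CCC23OCCO3 | intermediate
4 | keto ester: methyl ester, C3=O, C4 (CH3 α, CO2CH3 β), C5=C6, C10 CH3 β, C8 dioxolane | C[C@]12CCC(=O)[C@](C)(C(=O)OC)C1=CCC23OCCO3 | intermediate
5 | tosylhydrazone of 4 at C3 | C[C@]12CCC(=NNS(=O)(=O)c3ccc(C)cc3)[C@](C)(C(=O)OC)C1=CCC24OCCO4 | intermediate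
6 | deoxo ester: as 4 with C3 = CH2 | C[C@]12CCC[C@](C)(C(=O)OC)C1=CCC23OCCO3 | intermediate
7 | β,γ-unsaturated acid: free C19 acid of 6 | C[C@]12CCC[C@](C)(C(=O)O)C1=CCC23OCCO3 | intermediate
8 | iodo lactone: 19,6β-olide, 5α-iodo, C8 dioxolane | C[C@@]12CCC[C@]3(C)C(=O)O[C@H](CC14OCCO4)[C@]23I | intermediate
9 | lactone ketal: 19,6β-olide, 5α-H, C8 dioxolane | C[C@@]12CCC[C@]3(C)C(=O)O[C@H](CC14OCCO4)[C@H]23 | intermediate
10 | keto lactone: 19,6β-olide, 5α-H, C8 ketone in the five-membered ring | C[C@@]12CCC[C@]3(C)C(=O)O[C@H](CC1=O)[C@H]23 | intermediate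
11 | (R)-malic acid | OC(=O)C[C@@H](O)C(=O)O | starting material
12 | 2-[(2R,4R)-2-tert-butyl-5-oxo-1,3-dioxolan-4-yl]acetic acid (cis) | OC(=O)C[C@H]1O[C@@H](C(C)(C)C)OC1=O | intermediate
13 | 2-[(2R,4R)-2-tert-butyl-5-oxo-4-(prop-2-yn-1-yl)-1,3-dioxolan-4-yl]acetic acid | OC(=O)C[C@@]1(CC#C)O[C@@H](C(C)(C)C)OC1=O | intermediate
14 | (2R,5R)-2-tert-butyl-5-(2-hydroxyethyl)-5-(prop-2-yn-1-yl)-1,3-dioxolan-4-one | OCC[C@@]1(CC#C)O[C@@H](C(C)(C)C)OC1=O | intermediate
15 | (3R)-3-hydroxy-3-(prop-2-yn-1-yl)oxolan-2-one | C#CC[C@@]1(O)CCOC1=O | intermediate
16 | (3R)-3-(prop-2-yn-1-yl)oxolane-2,3-diol (lactol, C2 epimers) | C#CC[C@@]1(O)CCOC1O | intermediate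
17 | (3R)-2-methoxy-3-(prop-2-yn-1-yl)oxolan-3-ol (C2 epimers) | C#CC[C@@]1(O)CCOC1OC | intermediate
18 | alkyne diol: keto lactone 10 with C8 as tertiary alcohol (OH β) bearing α-C9≡C11–C12H2–C13(OH) of 17 (13R, C16 epimers) | C[C@@]12CCC[C@]3(C)C(=O)O[C@H](C[C@@]1(O)C#CC[C@@]4(O)CCOC4OC)[C@H]23 | intermediate
19 | enol ether carbinol: 8β-OH, C8 bearing the 4,5-dihydrofuran-2-yl ring (C9=C11, O–C13 spiro, 13R, C16 epimers) | C[C@@]12CCC[C@]3(C)C(=O)O[C@H](C[C@@]1(O)C5=CC[C@]4(CCOC4OC)O5)[C@H]23 | intermediate
20 | spiro ketone: six-membered ring B, C8=O, 9α,13-epoxy (13R), 19,6β-olide, C16 methyl acetal (C16 epimers) | C[C@@]12CCC[C@]3(C)C(=O)O[C@H](CC(=O)[C@]14CC[C@]5(CCOC5OC)O4)[C@H]23 | intermediate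
21 | keto dilactone: as 20 with C16 lactone carbonyl | C[C@@]12CCC[C@]3(C)C(=O)O[C@H](CC(=O)[C@]14CC[C@]5(CCOC5=O)O4)[C@H]23 | intermediate
22 | CNP0105047.2: 8β,17-epoxy-9α,13-epoxy-labdane-19,6β:16,15-diolide (13R) | C[C@@]12CCC[C@]3(C)C(=O)O[C@H](C[C@@]4(CO4)[C@]14CC[C@]1(CCOC1=O)O4)[C@H]23 | target

**Step count and risks**

Total step count: 16. Longest linear sequence: 12 steps (steps 1–8, then 13–16).

Steps most likely to fail:

1. Step 14 (proposed new method). The gold-activated alkyne may be diverted into Meyer–Schuster isomerisation or hydration before the hindered 5-endo closure. Protonation of the enol ether may also be reversible, so that the unstrained five-membered ring expands too slowly and the oxocarbenium ion is lost. The fallback uses known chemistry only, sets out from 17 and 10 and comes back at 20. Alkynol 17 is cycloisomerised on its own with Mo(CO)6 and Et3N under irradiation (endo-selective alkynol cycloisomerisation through the metal vinylidene) to the spiro dihydrofuran F1. F1 is lithiated at its enol ether CH (t-BuLi, THF, −78 → 0 °C), transmetalated with CeCl3 and added to ketone 10, which should give the enol ether carbinol 19, this time isolated. Treatment of 19 with N-bromosuccinimide (propylene oxide, i-PrOH, −78 °C) is the bromonium-induced, irreversible form of the pinacol-type ring expansion known for dihydrofuranyl carbinols of unstrained ketones, and should give the 11-bromo ketone F2. Radical debromination with n-Bu3SnH and AIBN returns 20.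

2. Step 16. The basic ylide may deprotonate C7, followed by β-elimination of the C6 carboxylate and opening of the 19,6-lactone, or it may add to the spiro-lactone carbonyl. The fallback sets out from 21 and comes back at 22. Non-basic Takai–Lombardo methylenation (Zn, CH2Br2, TiCl4, THF/CH2Cl2) should give the 8(17)-methylene dilactone F3. A peracid would attack the open α-face and give the wrong epoxide, so F3 is instead treated with N-bromosuccinimide in aqueous DME (bromonium on the α-face, water at C8 from the β-face) to give the bromohydrin F4. Ag2O then closes F4 to the 8β,17-epoxide 22.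

3. Step 4. Condensation of the hydrazide at the carbonyl flanked by quaternary C4 may be slow or incomplete, or the diazene may not fragment cleanly. The fallback sets out from 4 and comes back at 6. NaBH4 (MeOH, 0 °C) reduces the C3 ketone to the hydroxy ester F5 (C3 epimers are irrelevant). NaH, CS2 and MeI give the xanthate F6. Barton–McCombie deoxygenation with n-Bu3SnH at high concentration (so that hydrogen transfer outruns 3-exo closure of the homoallylic radical onto C5=C6) returns 6.

**Further compounds**

F1 | step 14 | (5R)-6-methoxy-1,7-dioxaspiro[4.4]non-2-ene (C6 epimers) | C1=CC[C@]2(CCOC2OC)O1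
F2 | step 14 | 11-bromo derivative of spiro ketone 20 (C11 and C16 epimers) | C[C@@]12CCC[C@]3(C)C(=O)O[C@H](CC(=O)[C@]14C(Br)C[C@]5(CCOC5OC)O4)[C@H]23
F3 | step 16 | 8(17)-methylene dilactone (C8=CH2 in place of C8=O of 21) | C[C@@]12CCC[C@]3(C)C(=O)O[C@H](CC(=C)[C@]14CC[C@]5(CCOC5=O)O4)[C@H]23
F4 | step 16 | bromohydrin: 8β-hydroxy-17-bromo dilactone | C[C@@]12CCC[C@]3(C)C(=O)O[C@H](C[C@@](O)(CBr)[C@]14CC[C@]5(CCOC5=O)O4)[C@H]23
F5 | step 4 | 3-hydroxy ester (C3 epimers) from keto ester 4 | C[C@]12CCC(O)[C@](C)(C(=O)OC)C1=CCC23OCCO3
F6 | step 4 | S-methyl xanthate of F5 (C3 epimers) | C[C@]12CCC(OC(=S)SC)[C@](C)(C(=O)OC)C1=CCC23OCCO3
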